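Friday's flask keeps a leftover: from 2.00 min on, about 70.0% of its starting material lies unreacted. Sunday's flask, with twice the free catalyst, leaves more, about 82.8%.

| flask | starting material | second substrate | reagent | protic impurity | free catalyst | remark | time |
|---|---|---|---|---|---|---|---|
| Friday's | 0.050 M (fed, over 80 s) | 0.10 M | 0.0525 M | 0.025 M | 55 µM | the very flask that is asked about, followed so far |  |
| Sunday's | 0.050 M (fed, over 80 s) | 0.10 M | 0.0525 M | 0.025 M | 110 µM | run made earlier |  |
| flask | 0.050 M (fed, over 80 s) | 0.100 M | 0.0525 M | 0.0250 M | 55 µM |  | 30 min |

- Friday's (time / min: starting material / %, side product / %, target / %): 1.00: 46.4, 27.2, 0.7; 2.00: 69.8, 29.6, 0; 3.00: 69.2, 29.5, 0.4; 4.00: 70.5, 31.1, 0.1; 5.00: 68.9, 28.9, 0; 6.00: 70.0, 29.7, 0.2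
- Sunday's (time / min: starting material / %, side product / %, target / %): 1.33: 82.4, 18.6, 0.6; 4.00: 82.2, 18.0, 0; 8.00: 82.8, 17.7, 0.1; 12.0: 82.3, 18.1, 0; 15.0: 82.4, 17.1, 0; 20.0: 82.8, 17.3, 0.5

(each reading ± 0.5 percentage points)

- a species is counted by the starting material in it: one side product counts as two
- the reaction counts as stopped when no species that holds the starting material changes by six tenths of a point or more over the second half of the time
- percentages count the whole charge, also what has not yet gone in

1. which holds at 30 min: what has brought the reaction to rest, or that it has not come to rest (the reagent has run out first / all of the starting material has reacted / no working catalyst is left / it is still moving / forward and back rates have come level)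
2. conversion of starting material at 30 min
3. amount of side product at 30 min, in percent of the starting material charged

I build the flask up one process at a time. First comes the main step, as I assume it: the catalyst joins starting material to reagent, giving target, and target takes a further starting material to give side product. One side product then costs one reagent and two starting material, so a full charge needs

need = 0.0250 M of reagent,

less than the 0.0525 M charged. This step by itself points to full conversion, and Friday's flask stops far short of it.

Next I add the second substrate, charged at 0.100 M, as a rival for the same catalyst and the same reagent. Then a fixed reagent charge can split. With R the reagent charge, S the starting material charge and y the plateau side product as a share of S, I read y = 29.8% on Friday and y = 17.8% on Sunday. I call W the reagent not taken up by side product: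

W = R − S·y/2

Friday: W = 0.0451 M
Sunday: W = 0.0480 M

Sunday's W is larger, so more catalyst can shift the split while the total stays fixed. Friday's W is also less than the second substrate charged, so the rival has room to take it.

Last comes the protic impurity, 0.0250 M. The readings do not show its partner, so it changes nothing in my number; any reagent it takes sits inside W.

Friday's flask stays flat to 6.00 min and Sunday's to 20.0 min, so for 30 min I keep Friday's plateau: side product and conversion near 29.8%, with the reagent as limiting reagent.

The forecast says no working catalyst is left, with conversion 30% and side product 29.8%, and holds that “A fixed stoichiometric limit also wouldn't give plateaus that depend on catalyst”. We differ on the first question, and our two numbers lie close.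

The flask gives: the reagent has run out first, with 0% of its reagent left at 30.0 min; conversion 29.9%, side product 29.8%.

    starting material + free catalyst ⇌ catalyst intermediate A (K = 280 L mol⁻¹, k = 820 L mol⁻¹ s⁻¹)
    reagent + catalyst intermediate A → free catalyst + target (k = 2600 L mol⁻¹ s⁻¹)
    second substrate + free catalyst ⇌ catalyst intermediate B (K = 48.0 L mol⁻¹, k = 770 L mol⁻¹ s⁻¹)
    reagent + catalyst intermediate B → free catalyst + second product (k = 3000 L mol⁻¹ s⁻¹)
    starting material + target → side product (k = 5.20 L mol⁻¹ s⁻¹)
    second substrate + protic impurity → quenched substrate (k = 0.250 L mol⁻¹ s⁻¹)

The flask's second product stands at 0.0450 M, level with W. The neighbour charged with 2.2 × 10⁻⁴ M of free catalyst ends at 9.92% side product, which gives W = 0.0500 M, and it holds 0.0500 M of second product. The flask has come to rest: its largest change over the second half of the time is 0 percentage points. At 300 min, ten times the time, conversion is still 29.9% and side product 29.8%.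

The readings are calculated with constants of no real substance; scatter was added.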